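**Strategy**

Everything rests on an aldol disconnection of the C7–C8 bond of the glycerol chain (C7: benzylic carbinol carbon on guaiacyl ring A; C8: carbon carrying the aryl ether oxygen of ring B; C9: the CH2OH carbon). The feature exploited is the syn (threo) pairing of the C7 hydroxyl and the C8 aryloxy group next to C9, which becomes the retron of a glycolate-type Evans syn aldol once C9 is raised to an imide carbonyl. In one operation the boron enolate of an (R)-4-benzyloxazolidinone aryloxyacetyl imide, already carrying ring B and its protected side chain, adds to O-acetylvanillin, forming C7–C8 and setting both stereocentres; one hydride step then unveils the target.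

Key step: step 3

Remark: sinapyl alcohol, (R)-4-benzyl-3-(2-chloroacetyl)oxazolidin-2-one and vanillin acetate are taken as catalogue compounds; C7, C8 and C9 follow lignan numbering.

**Route**

Step 1
Reactants: 1 sinapyl alcohol, (E)-4-(3-hydroxyprop-1-en-1-yl)-2,6-dimethoxyphenol; 2 (R)-4-benzyl-3-(2-chloroacetyl)oxazolidin-2-one
Product: 3 (R)-4-benzyl-3-{2-[4-((E)-3-hydroxyprop-1-en-1-yl)-2,6-dimethoxyphenoxy]acetyl}oxazolidin-2-one
Conditions: K2CO3, NaI (cat.), acetone, 40 °C, argon
Reagents that add atoms: none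
Why: Williamson ether synthesis in which K2CO3 deprotonates only the phenol (far more acidic than the allylic alcohol) and the phenoxide should displace the halide of the activated alpha-halo imide by SN2 after in situ Finkelstein exchange, leaving the auxiliary stereocentre untouched.

Step 2
Reactants: 3 (R)-4-benzyl-3-{2-[4-((E)-3-hydroxyprop-1-en-1-yl)-2,6-dimethoxyphenoxy]acetyl}oxazolidin-2-one
Product: 4 (E)-3-{4-[2-((R)-4-benzyl-2-oxooxazolidin-3-yl)-2-oxoethoxy]-3,5-dimethoxyphenyl}allyl acetate
Conditions: Ac2O, pyridine, DMAP (cat.), CH2Cl2, 0 → 23 °C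
Reagents that add atoms: acetic anhydride CC(=O)OC(C)=O
Why: DMAP-catalysed O-acylation of the only free hydroxyl should mask it against borylation in step 3 as an ester that the final hydride step removes; no stereocentre is involved.

Step 3
Reactants: 4 (E)-3-{4-[2-((R)-4-benzyl-2-oxooxazolidin-3-yl)-2-oxoethoxy]-3,5-dimethoxyphenyl}allyl acetate; 5 vanillin acetate, 4-formyl-2-methoxyphenyl acetate
Product: 8 (R)-4-benzyl-3-[(2R,3S)-3-(4-acetoxy-3-methoxyphenyl)-2-{4-[(E)-3-acetoxyprop-1-en-1-yl]-2,6-dimethoxyphenoxy}-3-hydroxypropanoyl]oxazolidin-2-one, via Z-dibutylboron enolate 6 (not isolated), via dibutylboron aldolate 7 (not isolated)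
Conditions: n-Bu2BOTf, i-Pr2NEt, CH2Cl2, −78 → 0 °C; then 5, −78 → 0 °C; MeOH, pH 7 buffer (NaH2PO4/Na2HPO4), 0 °C, no H2O2
Reagents that add atoms: none
Why: Soft enolisation of 4 (boron triflate on the imide carbonyl, amine deprotonation) should give only the Z enolate 6 with the aryloxy group cis to OB, which adds to aldehyde 5 through a closed Zimmerman–Traxler chair with boron bridging both oxygens, and the resulting aldolate 7 is released by peroxide-free methanolysis so that the aryl acetate is spared. The closest known reaction type is the Evans syn aldol of alkoxyacetyl (glycolate-type) oxazolidinone imides with aromatic aldehydes; no ring of the target is closed, the chair being only a transient array. C8 is controlled by the (R)-benzyl group of the auxiliary, which in the dipole-opposed conformer shields one enolate face so that the aldehyde bonds to the other, giving 2R in 8 (this centre reads 8S in the target only because C9 drops in priority on reduction). C7 is controlled by the enolate geometry, the Z enolate with the aryl group of 5 equatorial in the chair giving the syn (threo) relationship and hence 7S. The step needs enolisation of the imide CH2 in preference to the two acetyl groups and addition to the aldehyde only, which the far more acidic, bidentately activated imide and the low temperature should secure. The 4-acetoxy group makes 5 a good electrophile and keeps the new benzylic C7–O bond from ionising during work-up.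

Step 4
Reactants: 8 (R)-4-benzyl-3-[(2R,3S)-3-(4-acetoxy-3-methoxyphenyl)-2-{4-[(E)-3-acetoxyprop-1-en-1-yl]-2,6-dimethoxyphenoxy}-3-hydroxypropanoyl]oxazolidin-2-one
Product: 9 (1S,2S)-1-(4-hydroxy-3-methoxyphenyl)-2-{4-[(E)-3-hydroxyprop-1-en-1-yl]-2,6-dimethoxyphenoxy}propane-1,3-diol (threo-(7S,8S)-guaiacylglycerol 8-O-4′-sinapyl alcohol ether)
Conditions: LiBH4 (excess), THF, MeOH, 0 → 23 °C; aq. NH4Cl
Reagents that add atoms: none
Why: Borohydride reduction of the N-acyloxazolidinone at its exocyclic carbonyl should give the C9 primary alcohol and free auxiliary while the same reagent reductively cleaves the aryl and allyl acetates, and neither C7 nor C8 should epimerise because C8 loses its acidifying carbonyl at once and the work-up is near neutral.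

**Compound list**

1 | sinapyl alcohol, (E)-4-(3-hydroxyprop-1-en-1-yl)-2,6-dimethoxyphenol | COc1cc(/C=C/CO)cc(OC)c1O | starting material
2 | (R)-4-benzyl-3-(2-chloroacetyl)oxazolidin-2-one | O=C(CCl)N1C(=O)OC[C@H]1Cc1ccccc1 | starting material
3 | (R)-4-benzyl-3-{2-[4-((E)-3-hydroxyprop-1-en-1-yl)-2,6-dimethoxyphenoxy]acetyl}oxazolidin-2-one | COc1cc(/C=C/CO)cc(OC)c1OCC(=O)N1C(=O)OC[C@H]1Cc1ccccc1 | intermediate
4 | (E)-3-{4-[2-((R)-4-benzyl-2-oxooxazolidin-3-yl)-2-oxoethoxy]-3,5-dimethoxyphenyl}allyl acetate | COc1cc(/C=C/COC(C)=O)cc(OC)c1OCC(=O)N1C(=O)OC[C@H]1Cc1ccccc1 | intermediate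
5 | vanillin acetate, 4-formyl-2-methoxyphenyl acetate | COc1cc(C=O)ccc1OC(C)=O | starting material
6 | Z-dibutylboron enolate of 4 (aryloxy cis to OB), not isolated | CCCCB(CCCC)O/C(=C\Oc1c(OC)cc(/C=C/COC(C)=O)cc1OC)N1C(=O)OC[C@H]1Cc1ccccc1 | intermediate
7 | dibutylboron aldolate (O-dibutylboryl derivative of 8), not isolated | COc1cc([C@H](OB(CCCC)CCCC)[C@H](C(=O)N2C(=O)OC[C@H]2Cc2ccccc2)Oc3c(OC)cc(/C=C/COC(C)=O)cc3OC)ccc1OC(C)=O | intermediate
8 | (R)-4-benzyl-3-[(2R,3S)-3-(4-acetoxy-3-methoxyphenyl)-2-{4-[(E)-3-acetoxyprop-1-en-1-yl]-2,6-dimethoxyphenoxy}-3-hydroxypropanoyl]oxazolidin-2-one | COc1cc([C@H](O)[C@H](C(=O)N2C(=O)OC[C@H]2Cc2ccccc2)Oc3c(OC)cc(/C=C/COC(C)=O)cc3OC)ccc1OC(C)=O | intermediate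
9 | (1S,2S)-1-(4-hydroxy-3-methoxyphenyl)-2-{4-[(E)-3-hydroxyprop-1-en-1-yl]-2,6-dimethoxyphenoxy}propane-1,3-diol | COc1cc([C@H](O)[C@H](CO)Oc2c(OC)cc(/C=C/CO)cc2OC)ccc1O | target

**Step count and risks**

Total step count: 4. Longest linear sequence: 4 steps (1 → 3 → 4 → 8 → 9).

Steps most likely to fail:

Step 3. The boron triflate may ionise or transfer the acetyl group of the electron-rich cinnamyl acetate, and the peroxide-free work-up may release the boron aldolate incompletely. The fallback sets out from 3 and comes back at 9, changing the protecting-group logic and the endgame. Compound 3 is silylated (TBSCl, imidazole, DMF) to (R)-4-benzyl-3-{2-[4-((E)-3-(tert-butyldimethylsilyloxy)prop-1-en-1-yl)-2,6-dimethoxyphenoxy]acetyl}oxazolidin-2-one F1. Vanillin is silylated in the same way to 4-(tert-butyldimethylsilyloxy)-3-methoxybenzaldehyde F2. The boron aldol of F1 with F2, now with the usual buffered H2O2 work-up that silyl ethers tolerate, should give the bis-silyl syn aldol adduct F3. LiBH4 in THF/MeOH then removes the auxiliary to give the bis-silyl 1,3-diol F4, and TBAF buffered with AcOH in THF at 0 °C removes both silyl groups to give 9.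

Step 1. The phenoxide or carbonate may attack the imide carbonyls (acyl transfer and loss of the auxiliary) instead of the CH2Cl carbon, or the acidic chloroacetyl imide may self-condense. The fallback sets out from 1 and comes back at 4, building the aryloxyacetic acid first and attaching the auxiliary afterwards. Compound 1 is alkylated with methyl bromoacetate (K2CO3, acetone) to methyl 2-{4-[(E)-3-hydroxyprop-1-en-1-yl]-2,6-dimethoxyphenoxy}acetate F5. Saponification (LiOH, THF/H2O) gives the hydroxy acid F6, and acetylation (Ac2O, pyridine, aqueous work-up) gives 2-{4-[(E)-3-acetoxyprop-1-en-1-yl]-2,6-dimethoxyphenoxy}acetic acid F7. Activation of F7 as the pivaloyl mixed anhydride (PivCl, Et3N, THF, −20 °C) and addition of (R)-4-benzyloxazolidin-2-one and LiCl should give 4.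

Step 4. The beta-hydroxy imide may fragment by retro-aldol in the basic hydride medium before the imide is reduced, or the allyl acetate may be cleaved incompletely. The fallback sets out from 8 and comes back at 9, capping the aldol hydroxyl before reduction. Compound 8 is silylated (TESOTf, 2,6-lutidine, CH2Cl2, −78 °C) to the C7 triethylsilyl ether F8, which cannot undergo retro-aldol. LiBH4 in THF/MeOH then reduces the imide and both acetates to give the C7-O-triethylsilyl triol F9, and buffered fluoride (Et3N·3HF, THF, 0 °C) releases the C7 hydroxyl to give 9.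

**Further compounds**

F1 | step 3 | (R)-4-benzyl-3-{2-[4-((E)-3-(tert-butyldimethylsilyloxy)prop-1-en-1-yl)-2,6-dimethoxyphenoxy]acetyl}oxazolidin-2-one | COc1cc(/C=C/CO[Si](C)(C)C(C)(C)C)cc(OC)c1OCC(=O)N1C(=O)OC[C@H]1Cc1ccccc1
F2 | step 3 | 4-(tert-butyldimethylsilyloxy)-3-methoxybenzaldehyde | COc1cc(C=O)ccc1O[Si](C)(C)C(C)(C)C
F3 | step 3 | (R)-4-benzyl-3-[(2R,3S)-3-(4-(tert-butyldimethylsilyloxy)-3-methoxyphenyl)-2-{4-[(E)-3-(tert-butyldimethylsilyloxy)prop-1-en-1-yl]-2,6-dimethoxyphenoxy}-3-hydroxypropanoyl]oxazolidin-2-one | COc1cc([C@H](O)[C@H](C(=O)N2C(=O)OC[C@H]2Cc2ccccc2)Oc3c(OC)cc(/C=C/CO[Si](C)(C)C(C)(C)C)cc3OC)ccc1O[Si](C)(C)C(C)(C)C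
F4 | step 3 | (1S,2S)-1-(4-(tert-butyldimethylsilyloxy)-3-methoxyphenyl)-2-{4-[(E)-3-(tert-butyldimethylsilyloxy)prop-1-en-1-yl]-2,6-dimethoxyphenoxy}propane-1,3-diol | COc1cc([C@H](O)[C@H](CO)Oc2c(OC)cc(/C=C/CO[Si](C)(C)C(C)(C)C)cc2OC)ccc1O[Si](C)(C)C(C)(C)C
F5 | step 1 | methyl 2-{4-[(E)-3-hydroxyprop-1-en-1-yl]-2,6-dimethoxyphenoxy}acetate | COC(=O)COc1c(OC)cc(/C=C/CO)cc1OC
F6 | step 1 | 2-{4-[(E)-3-hydroxyprop-1-en-1-yl]-2,6-dimethoxyphenoxy}acetic acid | OC(=O)COc1c(OC)cc(/C=C/CO)cc1OC
F7 | step 1 | 2-{4-[(E)-3-acetoxyprop-1-en-1-yl]-2,6-dimethoxyphenoxy}acetic acid | CC(=O)OC/C=C/c1cc(OC)c(OCC(O)=O)c(OC)c1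
F8 | step 4 | (R)-4-benzyl-3-[(2R,3S)-3-(4-acetoxy-3-methoxyphenyl)-2-{4-[(E)-3-acetoxyprop-1-en-1-yl]-2,6-dimethoxyphenoxy}-3-(triethylsilyloxy)propanoyl]oxazolidin-2-one | COc1cc([C@H](O[Si](CC)(CC)CC)[C@H](C(=O)N2C(=O)OC[C@H]2Cc2ccccc2)Oc3c(OC)cc(/C=C/COC(C)=O)cc3OC)ccc1OC(C)=O
F9 | step 4 | (2S,3S)-3-(4-hydroxy-3-methoxyphenyl)-2-{4-[(E)-3-hydroxyprop-1-en-1-yl]-2,6-dimethoxyphenoxy}-3-(triethylsilyloxy)propan-1-ol | COc1cc([C@H](O[Si](CC)(CC)CC)[C@H](CO)Oc2c(OC)cc(/C=C/CO)cc2OC)ccc1O
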